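## The problem

Target 31 is an open C18 chain, numbered here from C1 (the CH2 on C3 of the furan) to C18 (the terminal CMe2 carbon). It carries CO2Me on C4, an isopropenyl group on C7, a methyl on C10 and CO2H on C14; no ring has to be formed, because the furan can be bought. Three trisubstituted alkenes of three different kinds must each be made with defined geometry: the Z enoate C3=C4 (ester cis to C2, the less stable arrangement), the unactivated E alkene C9=C10, and the E enoic acid C13=C14 (acid trans to C12). The only stereocentre, C7 (S), is a CH between two methylenes and far from any polar group, so nothing in the molecule can direct its formation; it has to come from a chiral reagent or catalyst. Its hydrogen is allylic to the isopropenyl group, so once C7 is set, strong acid, strong base and alkene-isomerising metals must be kept away. The 3-alkylfuran does not tolerate strong acid, halogens or quinone oxidants, the Z enoate can isomerise under nucleophilic or radical conditions, and the methyl ester and the free acid must stay distinguishable to the end. The feature that opens the route is that C7 has two CH2 neighbours (C6 and C8) and one sp2 substituent, and that C8 is the allylic methylene of C9=C10. C7 can therefore be the carbenoid carbon of a lithiated O-alkyl carbamate that inserts into the C8–B bond of an allylic boronate, and the boron left on C7 can then be exchanged for the isopropenyl group.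

## Retrosynthesis

**31 from 30.** The free acid is released last from the allyl ester 30. An allyl ester can be removed with zerovalent palladium and an amine under neutral conditions that leave the methyl ester, the furan and all four alkenes alone. A tert-butyl ester would need acid, and a silylethyl ester would clash with the fluoride step already needed for the silyl ether.

**30 from 25 and 29 (C13=C14).** Cutting the E enoate gives aldehyde 25 and the α-branched stabilised ylide 29. This is the one cut on this arm that sets the geometry while it joins the pieces: an ester-stabilised ylide with an α-alkyl group gives the E enoate. Cutting C12–C13 or C14–C15 would form a bond without deciding the geometry. Eight carbons (C14–C18, the acid carbon and two methyls) leave in one convergent step. Ylide 29 comes from the parent ylide 26 and bromide 27.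

**25 from 23 through 24.** The C13 aldehyde is traced to a silyl-protected primary alcohol. A TBDPS ether is chosen rather than a benzyl-type ether because its removal needs fluoride, not a quinone oxidant, and so can be done with the furan present.

**23 from 17 and 22 (C3=C4).** The Z enoate is cut into the small unbranched aldehyde 22 and the bis(trifluoroethyl) phosphonate 17, which carries the whole C5–C13 fragment as its α-substituent. A kinetically controlled olefination of this type is the most direct way to the less stable geometry. Making C4–C5 by cross-coupling is the main competitor and is weighed under Alternative 1. Aldehyde 22 comes from 18 and 19 through alcohol 21.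

**17 from 15 and 16 (C4–C5).** The α-substituent is attached by alkylating the phosphonoacetate 16 with primary iodide 15. The iodide comes from alcohol 14, and 14 from the bis-silyl ether 13 by selective loss of the smaller silyl group. The C5 arm is built before the C13 arm so that the basic alkylation and olefination meet only a robust silyl ether at C13.

**13 from 10 (C7–isopropenyl).** The isopropenyl group is put on C7 in place of boron by an iodine-induced alkenyl boronate olefination that keeps the configuration of the migrating carbon. This reduces the stereochemical problem to a secondary boronic ester.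

**10 from 2 and 7 (C7–C8, the key cut).** The secondary boronate 10 is divided into carbamate 2 (C5–C7) and the E allylic boronate 7 (C8–C13). Cutting C6–C7 instead would need a β-oxygenated ethyl boronate, which eliminates readily. Using an isopropenyl boronate as the boron partner would leave no boron on C7 for a later stereoretentive exchange. The C7–C8 cut gives two fragments of similar size, uses a good migrating group (an allylic CH2) and leaves the already fixed C9=C10 geometry untouched. The forward reaction must select one enantiotopic proton of 2 and shift the allyl group through its boron-bound carbon.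

**2 from 1; 7 from 3 through 4 and 6.** Carbamate 2 is one step from the commercial mono-silylated diol 1. The E geometry of C9=C10 in 7 is fixed by syn methylmetalation of the terminal alkyne 4, and C8 is added as a one-carbon electrophile to give allylic alcohol 6. The five-carbon alkynol 3 is used so that C13 is already present as a protected alcohol and no later one-carbon extension is needed.

## Roads not taken

**Alternative 1:** The cut is C4–C5, made at the very end. The alkylzinc iodide A3 of the complete C5–C18 fragment (tert-butyl ester on C14) would couple under zerovalent palladium, for example Pd(PPh3)4, with methyl (E)-2-iodo-5-(furan-3-yl)pent-2-enoate A2, whose geometry comes from a syn-hydrometalation–iodination sequence. The product is the tert-butyl ester A1 of the target.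
- Merits: the Z enoate geometry is fixed stereospecifically and carried through by retention, and the step is highly convergent.
- Weak points: it does not address C7, which would still need its own method. Zinc insertion would have to be done late on a primary iodide in a molecule that already holds an enoate and three alkenes. sp3–sp2 couplings of α-iodoenoates compete with reduction and homocoupling, and the α-palladated enoate can lose its geometry. The tert-butyl ester of A1 would have to be cleaved with acid beside the furan and the 1,1-disubstituted alkene.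
- Comparison: for the Z enoate alone this road is at least as secure as the olefination of step 12 and would save a step, since one coupling replaces steps 9 and 12. Against that, the chosen plan's defining step makes the stereocentre and a skeletal bond together, and its end-game is neutral throughout. Iodide 15 lies on the chosen route, so a coupling with A2 would remain open.

**Alternative 2:** The cut is C7–isopropenyl on a five-carbon enoate. Isopropenyl pinacol boronate A6 would add to the β-carbon of ethyl (E)-5-(tert-butyldimethylsilyloxy)pent-2-enoate A5 under a chiral diene complex made from [RhCl(C2H4)2]2, giving ethyl (S)-3-[2-(tert-butyldimethylsilyloxy)ethyl]-4-methylpent-4-enoate A4.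
- Merits: C7 and its isopropenyl group arrive in one catalytic step from very simple materials. In that respect it is better than the chosen plan, which needs a stoichiometric chiral diamine and two steps (5 and 6) for the same result.
- Weak points: α-substituted alkenyl boronates transmetalate slowly and protodeboronate. The catalyst must distinguish the faces of an acyclic enoate whose β-substituent is a flexible chain. A4 then has to be extended from its ester carbon (C9) into the E trisubstituted C9=C10 alkene, which has no stabilising group on either carbon, so the geometry problem that the chosen plan settles by carbometalation comes back in a harder form. The rest of the chain would be built linearly.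
- Comparison: cheaper at the stereocentre, more expensive everywhere else. The chosen plan sets against the catalytic step its convergence and the fact that C9=C10 enters with its geometry already fixed.

**Alternative 3:** The cut is C11–C12, with the alkene moved into place by a sigmatropic shift. The C9 allylic alcohol A8 (either epimer, with a 2-propenyl unit at C10=C11) would be heated with triethyl orthoacetate A9 and a trace of weak acid. The [3,3] shift through a six-membered chair would give the C13 ethyl ester A7 with the E C9=C10 alkene.
- Merits: the carbinol configuration does not matter, the chair places the C9 substituent equatorial and so favours the E alkene, and C13 arrives as an ester one reduction away from the aldehyde needed for the acid arm. For the C9–C13 segment this is as good as steps 2–4 of the chosen plan, and it avoids pyrophoric alkylaluminium reagents.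
- Weak points: it presupposes a substrate that already holds the C7 stereocentre and the isopropenyl group, so it solves none of the stereochemical problem. E selectivity in such rearrangements is high but not complete, and the minor Z isomer would be hard to remove from a nonpolar chain. The hot acidic medium acts on a compound whose C7–H is already allylic.
- Comparison: the chosen plan sets against the elegance of this alkene construction that one step creates C7, the C7–C8 bond and the handle for the isopropenyl group, and that the carbometalation geometry is set before any sensitive group is present.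

Key step: step 5

Assumption: s-BuLi with (+)-sparteine is taken to remove the pro-R proton of carbamate 2, the mirror image of the established pro-S preference of the (−)-enantiomer; the chain numbering C1–C18 defined above is used for all intermediates.

## Route

Step 1
Reactants: 1 3-(tert-butyldimethylsilyloxy)propan-1-ol
Product: 2 3-(tert-butyldimethylsilyloxy)propyl N,N-diisopropylcarbamate
Conditions: iPr2NCOCl, Et3N, CH2Cl2, reflux
Reagents that add atoms: N,N-diisopropylcarbamoyl chloride, CC(C)N(C(C)C)C(=O)Cl
Why: O-Carbamoylation of a primary alcohol; the hindered carbamate is the directing and leaving group needed in step 5, and the silyl ether is inert to the amine base.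

Step 2
Reactants: 3 pent-4-yn-1-ol
Product: 4 tert-butyl(pent-4-yn-1-yloxy)diphenylsilane
Conditions: TBDPSCl, imidazole, DMF, rt
Reagents that add atoms: tert-butylchlorodiphenylsilane, CC(C)(C)[Si](Cl)(c1ccccc1)c1ccccc1
Why: Standard silylation; the TBDPS ether is chosen because it should survive Me3Al, organolithiums, iodine and the later acid methanolysis of the TBS ether.

Step 3
Reactants: 4 tert-butyl(pent-4-yn-1-yloxy)diphenylsilane
Product: 6 (E)-6-(tert-butyldiphenylsilyloxy)-3-methylhex-2-en-1-ol, via alkenylalane 5 (not isolated)
Conditions: Me3Al, Cp2ZrCl2 (cat.), CH2Cl2, 0 °C to rt; then (CH2O)n, THF, 0 °C to rt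
Reagents that add atoms: trimethylaluminium, C[Al](C)C; paraformaldehyde (as formaldehyde), C=O
Why: Negishi zirconium-catalysed carboalumination adds methyl and aluminium syn across the terminal alkyne with aluminium on the terminal carbon; capture of alane 5 by formaldehyde with retention puts C8 cis to the new methyl, which is the E geometry of C9=C10.

Step 4
Reactants: 6 (E)-6-(tert-butyldiphenylsilyloxy)-3-methylhex-2-en-1-ol
Product: 7 2-[(E)-6-(tert-butyldiphenylsilyloxy)-3-methylhex-2-en-1-yl]-4,4,5,5-tetramethyl-1,3,2-dioxaborolane
Conditions: B2pin2, Pd(MeCN)4(BF4)2 (cat.), DMSO/MeOH, rt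
Reagents that add atoms: bis(pinacolato)diboron, CC1(C)OB(OC1(C)C)B1OC(C)(C)C(C)(C)O1
Why: Palladium-catalysed borylation of an allylic alcohol through an allylpalladium intermediate; boron should go to the unhindered terminus to give the linear primary allyl boronate, and the syn-allyl complex should preserve the E geometry.

Step 5
Reactants: 2 3-(tert-butyldimethylsilyloxy)propyl N,N-diisopropylcarbamate; 7 2-[(E)-6-(tert-butyldiphenylsilyloxy)-3-methylhex-2-en-1-yl]-4,4,5,5-tetramethyl-1,3,2-dioxaborolane
Product: 10 2-[(4E,7R)-9-(tert-butyldimethylsilyloxy)-1-(tert-butyldiphenylsilyloxy)-4-methylnon-4-en-7-yl]-4,4,5,5-tetramethyl-1,3,2-dioxaborolane, via lithiated carbamate 8 (not isolated), via boronate complex 9 (not isolated)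
Conditions: s-BuLi, (+)-sparteine, Et2O, −78 °C; then 7, −78 °C; then MgBr2·OEt2, −78 °C to reflux
Reagents that add atoms: none
Why: The s-BuLi/(+)-sparteine complex, held by the carbamate carbonyl, should remove the pro-R proton next to oxygen to give the configurationally stable (R)-organolithium 8. This adds to the boron of 7 with retention to give the tetracoordinate boronate 9. On warming with the magnesium Lewis acid, the allylic CH2 (C8) shifts from boron to C7 anti to the departing carbamate, forming C7–C8 with inversion at C7. The closest known reaction type is the lithiation–borylation of O-alkyl carbamates with pinacol boronic esters, a Matteson-type 1,2-metalate rearrangement. No ring is closed. The new stereocentre C7 is controlled only by the diamine, through the sequence retention (borylation) then inversion (migration), which should give the R boronate 10. The step needs selection between two enantiotopic protons, supplied by the reagent, and migration of the allyl group through its boron-bound carbon with no allylic transposition. The second is secured because no electrophile engages the γ-carbon and the allyl group never leaves boron, so the E alkene is carried over unchanged.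

Step 6
Reactants: 10 2-[(4E,7R)-9-(tert-butyldimethylsilyloxy)-1-(tert-butyldiphenylsilyloxy)-4-methylnon-4-en-7-yl]-4,4,5,5-tetramethyl-1,3,2-dioxaborolane
Product: 13 tert-butyl{[(4E,7R)-7-[2-(tert-butyldimethylsilyloxy)ethyl]-4,8-dimethylnona-4,8-dien-1-yl]oxy}diphenylsilane, via isopropenyl boronate complex 11 (not isolated), via iodo boronate 12 (not isolated)
Conditions: 2-bromopropene, t-BuLi, THF, −78 °C; then 10, −78 to 0 °C; I2, MeOH, −78 °C; NaOMe, MeOH, −78 °C to rt
Reagents that add atoms: 2-bromopropene (used as isopropenyllithium), C=C(C)Br
Why: Zweifel olefination: isopropenyllithium adds to boron (11), iodine activates the alkenyl group and triggers 1,2-migration of C7 with retention (12), and methoxide brings about anti elimination of boron and iodide to the 1,1-disubstituted alkene. C7 keeps its configuration, and the isolated trisubstituted alkene is far less nucleophilic than the alkenyl boronate complex, so it should not be iodinated at −78 °C.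

Step 7
Reactants: 13 tert-butyl{[(4E,7R)-7-[2-(tert-butyldimethylsilyloxy)ethyl]-4,8-dimethylnona-4,8-dien-1-yl]oxy}diphenylsilane
Product: 14 (3R,5E)-9-(tert-butyldiphenylsilyloxy)-6-methyl-3-(prop-1-en-2-yl)non-5-en-1-ol
Conditions: PPTS, MeOH, rt
Reagents that add atoms: none
Why: Acid-catalysed methanolysis of silyl ethers depends strongly on the size of the silyl group, so the primary TBS ether should be cleaved while the TBDPS ether and the alkenes stay untouched.

Step 8
Reactants: 14 (3R,5E)-9-(tert-butyldiphenylsilyloxy)-6-methyl-3-(prop-1-en-2-yl)non-5-en-1-ol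
Product: 15 tert-butyl{[(4E,7R)-7-(2-iodoethyl)-4,8-dimethylnona-4,8-dien-1-yl]oxy}diphenylsilane
Conditions: I2, PPh3, imidazole, CH2Cl2, 0 °C to rt
Reagents that add atoms: iodine, II
Why: Appel-type iodination of a primary alcohol through the alkoxyphosphonium ion; the buffered conditions do not touch the alkenes or the silyl ether.

Step 9
Reactants: 15 tert-butyl{[(4E,7R)-7-(2-iodoethyl)-4,8-dimethylnona-4,8-dien-1-yl]oxy}diphenylsilane; 16 methyl 2-[bis(2,2,2-trifluoroethoxy)phosphoryl]acetate
Product: 17 methyl (5S,7E)-2-[bis(2,2,2-trifluoroethoxy)phosphoryl]-11-(tert-butyldiphenylsilyloxy)-8-methyl-5-(prop-1-en-2-yl)undec-7-enoate (both C2 epimers)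
Conditions: NaH, THF/DMF, 0 to 50 °C (16 in excess)
Reagents that add atoms: none
Why: C-Alkylation of the sodium salt of a phosphonoacetate with a primary iodide forms C4–C5; an excess of 16 limits double alkylation, and the new centre at the phosphonate carbon is irrelevant because it becomes sp2 in step 12.

Step 10
Reactants: 18 3-bromofuran; 19 oxetane
Product: 21 3-(furan-3-yl)propan-1-ol, via 3-furyllithium 20 (not isolated)
Conditions: n-BuLi, THF, −78 °C; then oxetane, BF3·OEt2, −78 °C
Reagents that add atoms: none
Why: Bromine–lithium exchange at −78 °C gives the 3-lithiofuran without migration to C2, and BF3-activated ring opening of oxetane by the aryllithium supplies C1–C3 in one operation.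

Step 11
Reactants: 21 3-(furan-3-yl)propan-1-ol
Product: 22 3-(furan-3-yl)propanal
Conditions: Dess–Martin periodinane, NaHCO3, CH2Cl2, 0 °C to rt
Reagents that add atoms: none
Why: Dess–Martin oxidation of a primary alcohol; the buffered, non-acidic medium is compatible with the furan and stops at the aldehyde.

Step 12
Reactants: 17 methyl (5S,7E)-2-[bis(2,2,2-trifluoroethoxy)phosphoryl]-11-(tert-butyldiphenylsilyloxy)-8-methyl-5-(prop-1-en-2-yl)undec-7-enoate; 22 3-(furan-3-yl)propanal
Product: 23 methyl (Z)-2-[(3S,5E)-9-(tert-butyldiphenylsilyloxy)-6-methyl-3-(prop-1-en-2-yl)non-5-en-1-yl]-5-(furan-3-yl)pent-2-enoate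
Conditions: KN(SiMe3)2, 18-crown-6, THF, −78 °C
Reagents that add atoms: none
Why: Still–Gennari variant of the Horner–Wadsworth–Emmons reaction: with the electron-poor phosphonate and a dissociated potassium ion the first-formed adduct eliminates faster than it equilibrates, which places the ester cis to C2 (Z). α-Alkyl reagents of this kind are reliably Z-selective with unbranched aliphatic aldehydes.

Step 13
Reactants: 23 methyl (Z)-2-[(3S,5E)-9-(tert-butyldiphenylsilyloxy)-6-methyl-3-(prop-1-en-2-yl)non-5-en-1-yl]-5-(furan-3-yl)pent-2-enoate
Product: 24 methyl (Z)-5-(furan-3-yl)-2-[(3S,5E)-9-hydroxy-6-methyl-3-(prop-1-en-2-yl)non-5-en-1-yl]pent-2-enoate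
Conditions: Bu4NF, AcOH, THF, 0 °C to rt
Reagents that add atoms: none
Why: Fluoride cleavage of the silyl ether; buffering with acetic acid keeps the medium from becoming basic enough to hydrolyse the methyl ester or isomerise the Z enoate.

Step 14
Reactants: 24 methyl (Z)-5-(furan-3-yl)-2-[(3S,5E)-9-hydroxy-6-methyl-3-(prop-1-en-2-yl)non-5-en-1-yl]pent-2-enoate
Product: 25 methyl (Z)-5-(furan-3-yl)-2-[(3S,5E)-6-methyl-9-oxo-3-(prop-1-en-2-yl)non-5-en-1-yl]pent-2-enoate
Conditions: Dess–Martin periodinane, NaHCO3, CH2Cl2, 0 °C to rt
Reagents that add atoms: none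
Why: Dess–Martin oxidation under buffered conditions gives the C13 aldehyde without touching the furan, the enoate or the alkenes.

Step 15
Reactants: 26 allyl 2-(triphenyl-λ5-phosphanylidene)acetate; 27 5-bromo-2-methylpent-2-ene
Product: 29 allyl 6-methyl-2-(triphenyl-λ5-phosphanylidene)hept-5-enoate, via phosphonium bromide 28 (not isolated)
Conditions: NaI (cat.), MeCN, reflux; then aq. NaOH, CH2Cl2, rt
Reagents that add atoms: none
Why: C-Alkylation of an ester-stabilised phosphorus ylide with a primary halide, helped by iodide exchange; salt 28 is less acidic than the conjugate acid of 26, so proton transfer between ylide and salt should stay minor, and hydroxide then liberates the α-branched ylide.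

Step 16
Reactants: 25 methyl (Z)-5-(furan-3-yl)-2-[(3S,5E)-6-methyl-9-oxo-3-(prop-1-en-2-yl)non-5-en-1-yl]pent-2-enoate; 29 allyl 6-methyl-2-(triphenyl-λ5-phosphanylidene)hept-5-enoate
Product: 30 methyl (Z)-2-[(3S,5E,9E)-10-(allyloxycarbonyl)-6,14-dimethyl-3-(prop-1-en-2-yl)pentadeca-5,9,13-trien-1-yl]-5-(furan-3-yl)pent-2-enoate
Conditions: toluene, 80 °C
Reagents that add atoms: none
Why: Wittig olefination with an α-substituted ester-stabilised ylide, which puts the ester trans to C12 (E) through the less crowded oxaphosphetane; the salt-free neutral conditions should not disturb the Z enoate at C3=C4.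

Step 17
Reactants: 30 methyl (Z)-2-[(3S,5E,9E)-10-(allyloxycarbonyl)-6,14-dimethyl-3-(prop-1-en-2-yl)pentadeca-5,9,13-trien-1-yl]-5-(furan-3-yl)pent-2-enoate
Product: 31 (2E,6E,9S,12Z)-15-(furan-3-yl)-12-(methoxycarbonyl)-6-methyl-2-(4-methylpent-3-en-1-yl)-9-(prop-1-en-2-yl)pentadeca-2,6,12-trienoic acid
Conditions: Pd(PPh3)4 (cat.), morpholine, THF, rt; mild acidic work-up
Reagents that add atoms: none
Why: Tsuji–Trost deallylation: zerovalent palladium ionises only the allyl ester to an allylpalladium carboxylate and morpholine captures the allyl group. The methyl ester, furan and alkenes have no leaving group and are not affected.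

## Compound list

1 | 3-(tert-butyldimethylsilyloxy)propan-1-ol | OCCCO[Si](C)(C)C(C)(C)C | starting material
2 | 3-(tert-butyldimethylsilyloxy)propyl N,N-diisopropylcarbamate | CC(C)N(C(C)C)C(=O)OCCCO[Si](C)(C)C(C)(C)C | intermediate
3 | pent-4-yn-1-ol | C#CCCCO | starting material
4 | tert-butyl(pent-4-yn-1-yloxy)diphenylsilane | C#CCCCO[Si](c1ccccc1)(c1ccccc1)C(C)(C)C | intermediate
5 | [(E)-5-(tert-butyldiphenylsilyloxy)-2-methylpent-1-en-1-yl]dimethylalane | C[Al](C)/C=C(\C)CCCO[Si](c1ccccc1)(c1ccccc1)C(C)(C)C | intermediate (not isolated)
6 | (E)-6-(tert-butyldiphenylsilyloxy)-3-methylhex-2-en-1-ol | OC/C=C(\C)CCCO[Si](c1ccccc1)(c1ccccc1)C(C)(C)C | intermediate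
7 | 2-[(E)-6-(tert-butyldiphenylsilyloxy)-3-methylhex-2-en-1-yl]-4,4,5,5-tetramethyl-1,3,2-dioxaborolane | CC1(C)OB(C/C=C(\C)CCCO[Si](c2ccccc2)(c2ccccc2)C(C)(C)C)OC1(C)C | intermediate
8 | (R)-3-(tert-butyldimethylsilyloxy)-1-lithiopropyl N,N-diisopropylcarbamate (as its (+)-sparteine complex) | [Li][C@H](CCO[Si](C)(C)C(C)(C)C)OC(=O)N(C(C)C)C(C)C | intermediate (not isolated)
9 | lithium boronate complex of 8 and 7 (boron bearing pinacolate, the E allyl group and the carbamoyloxy carbon C7) | [Li+].CC1(C)O[B-](C/C=C(\C)CCCO[Si](c2ccccc2)(c2ccccc2)C(C)(C)C)([C@H](CCO[Si](C)(C)C(C)(C)C)OC(=O)N(C(C)C)C(C)C)OC1(C)C | intermediate (not isolated)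
10 | 2-[(4E,7R)-9-(tert-butyldimethylsilyloxy)-1-(tert-butyldiphenylsilyloxy)-4-methylnon-4-en-7-yl]-4,4,5,5-tetramethyl-1,3,2-dioxaborolane | CC1(C)OB(OC1(C)C)[C@H](C/C=C(\C)CCCO[Si](c1ccccc1)(c1ccccc1)C(C)(C)C)CCO[Si](C)(C)C(C)(C)C | intermediate
11 | lithium isopropenyl boronate complex of 10 (C7 unchanged) | [Li+].C=C(C)[B-]1(OC(C)(C)C(C)(C)O1)[C@H](C/C=C(\C)CCCO[Si](c1ccccc1)(c1ccccc1)C(C)(C)C)CCO[Si](C)(C)C(C)(C)C | intermediate (not isolated)
12 | iodo boronate: pinacol boronate of the tertiary carbon bearing CH3, CH2I and C7 (C7 as in 10, new centre as a mixture) | ICC(C)(B1OC(C)(C)C(C)(C)O1)[C@H](C/C=C(\C)CCCO[Si](c1ccccc1)(c1ccccc1)C(C)(C)C)CCO[Si](C)(C)C(C)(C)C | intermediate (not isolated)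
13 | tert-butyl{[(4E,7R)-7-[2-(tert-butyldimethylsilyloxy)ethyl]-4,8-dimethylnona-4,8-dien-1-yl]oxy}diphenylsilane | C=C(C)[C@H](C/C=C(\C)CCCO[Si](c1ccccc1)(c1ccccc1)C(C)(C)C)CCO[Si](C)(C)C(C)(C)C | intermediate
14 | (3R,5E)-9-(tert-butyldiphenylsilyloxy)-6-methyl-3-(prop-1-en-2-yl)non-5-en-1-ol | C=C(C)[C@H](C/C=C(\C)CCCO[Si](c1ccccc1)(c1ccccc1)C(C)(C)C)CCO | intermediate
15 | tert-butyl{[(4E,7R)-7-(2-iodoethyl)-4,8-dimethylnona-4,8-dien-1-yl]oxy}diphenylsilane | C=C(C)[C@H](C/C=C(\C)CCCO[Si](c1ccccc1)(c1ccccc1)C(C)(C)C)CCI | intermediate
16 | methyl 2-[bis(2,2,2-trifluoroethoxy)phosphoryl]acetate | COC(=O)CP(=O)(OCC(F)(F)F)OCC(F)(F)F | starting material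
17 | methyl (5S,7E)-2-[bis(2,2,2-trifluoroethoxy)phosphoryl]-11-(tert-butyldiphenylsilyloxy)-8-methyl-5-(prop-1-en-2-yl)undec-7-enoate (both C2 epimers) | C=C(C)[C@H](C/C=C(\C)CCCO[Si](c1ccccc1)(c1ccccc1)C(C)(C)C)CCC(C(=O)OC)P(=O)(OCC(F)(F)F)OCC(F)(F)F | intermediate
18 | 3-bromofuran | Brc1ccoc1 | starting material
19 | oxetane | C1COC1 | starting material
20 | furan-3-yllithium | [Li]c1ccoc1 | intermediate (not isolated)
21 | 3-(furan-3-yl)propan-1-ol | OCCCc1ccoc1 | intermediate
22 | 3-(furan-3-yl)propanal | O=CCCc1ccoc1 | intermediate
23 | methyl (Z)-2-[(3S,5E)-9-(tert-butyldiphenylsilyloxy)-6-methyl-3-(prop-1-en-2-yl)non-5-en-1-yl]-5-(furan-3-yl)pent-2-enoate | C=C(C)[C@H](C/C=C(\C)CCCO[Si](c1ccccc1)(c1ccccc1)C(C)(C)C)CC/C(=C/CCc1ccoc1)C(=O)OC | intermediate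
24 | methyl (Z)-5-(furan-3-yl)-2-[(3S,5E)-9-hydroxy-6-methyl-3-(prop-1-en-2-yl)non-5-en-1-yl]pent-2-enoate | C=C(C)[C@H](C/C=C(\C)CCCO)CC/C(=C/CCc1ccoc1)C(=O)OC | intermediate
25 | methyl (Z)-5-(furan-3-yl)-2-[(3S,5E)-6-methyl-9-oxo-3-(prop-1-en-2-yl)non-5-en-1-yl]pent-2-enoate | C=C(C)[C@H](C/C=C(\C)CCC=O)CC/C(=C/CCc1ccoc1)C(=O)OC | intermediate
26 | allyl 2-(triphenyl-λ5-phosphanylidene)acetate | C=CCOC(=O)C=P(c1ccccc1)(c1ccccc1)c1ccccc1 | starting material
27 | 5-bromo-2-methylpent-2-ene | CC(C)=CCCBr | starting material
28 | [1-(allyloxy)-6-methyl-1-oxohept-5-en-2-yl]triphenylphosphonium bromide | C=CCOC(=O)C(CCC=C(C)C)[P+](c1ccccc1)(c1ccccc1)c1ccccc1.[Br-] | intermediate (not isolated)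
29 | allyl 6-methyl-2-(triphenyl-λ5-phosphanylidene)hept-5-enoate | C=CCOC(=O)C(CCC=C(C)C)=P(c1ccccc1)(c1ccccc1)c1ccccc1 | intermediate
30 | methyl (Z)-2-[(3S,5E,9E)-10-(allyloxycarbonyl)-6,14-dimethyl-3-(prop-1-en-2-yl)pentadeca-5,9,13-trien-1-yl]-5-(furan-3-yl)pent-2-enoate | C=C(C)[C@H](C/C=C(\C)CC/C=C(\CCC=C(C)C)C(=O)OCC=C)CC/C(=C/CCc1ccoc1)C(=O)OC | intermediate
31 | (2E,6E,9S,12Z)-15-(furan-3-yl)-12-(methoxycarbonyl)-6-methyl-2-(4-methylpent-3-en-1-yl)-9-(prop-1-en-2-yl)pentadeca-2,6,12-trienoic acid (CNP0201108.2) | C=C(C)[C@H](C/C=C(\C)CC/C=C(\CCC=C(C)C)C(=O)O)CC/C(=C/CCc1ccoc1)C(=O)OC | target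

## Step count and weak points

Total step count: 17. Longest linear sequence: 13 steps (steps 2–9, 12–14, 16 and 17, from pent-4-yn-1-ol 3).

**Step 5 (key step).** Three processes could spoil it:
- migration of the silyl group from oxygen to the lithiated carbon, or other decay of the γ-silyloxy organolithium, during the long deprotonation;
- slow or incomplete 1,2-migration in the pinacol boronate complex, so that the complex reverts on work-up;
- incomplete or poorly selective deprotonation, which lowers the enantiomeric purity and lets free s-BuLi add to the boronate.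

Fallback, from 1 back to 10: alcohol 1 would be esterified with 2,4,6-triisopropylbenzoyl chloride to 3-(tert-butyldimethylsilyloxy)propyl 2,4,6-triisopropylbenzoate F1. Lithiation with s-BuLi/(+)-sparteine and trapping with Me3SnCl with retention would give the storable (R)-α-trimethylstannyl benzoate F2, whose enantiomeric purity can be checked before use. Tin–lithium exchange of F2 with n-BuLi in the presence of boronate 7, without diamine, would regenerate the (R)-α-lithio benzoate F3 only for an instant. Its boronate complex F4 carries the better benzoate leaving group and should rearrange to 10 without a Lewis acid. The carbenoid is then generated by exchange in the presence of its trap, not by slow deprotonation, while the C7–C8 disconnection stays the same.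

**Step 9.** The anion of the fluorinated phosphonoacetate is a weak nucleophile, so slow alkylation, elimination of the iodide or double alkylation could dominate. Fallback, from 15 back to 17:
- iodide 15 would be alkylated with the much more nucleophilic sodium salt of trimethyl phosphonoacetate to the dimethyl phosphonate F5;
- Me3SiBr would convert F5 into the bis(trimethylsilyl) phosphonate F6;
- oxalyl chloride with catalytic DMF would give the phosphonic dichloride F7;
- 2,2,2-trifluoroethanol and Et3N would turn F7 into 17.

This is the usual way in which substituted reagents of this type are made, and it separates C–C bond formation from the installation of the fluorinated ester groups.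

**Step 4.** Syn–anti interconversion of the allylpalladium intermediate could erode the E geometry, boron could be delivered to the tertiary terminus, or the product could protodeboronate in the protic medium. Fallback, from 4 (through alane 5) back to 7:
- alane 5 would be quenched with iodine to the (E)-vinyl iodide F8, tert-butyl[(E)-(5-iodo-4-methylpent-4-en-1-yl)oxy]diphenylsilane;
- iodine–lithium exchange with t-BuLi at −78 °C would give the alkenyllithium F9 with retention;
- addition to 2-(chloromethyl)-4,4,5,5-tetramethyl-1,3,2-dioxaborolane would give the chloromethyl boronate complex F10, whose 1,2-shift with loss of chloride delivers 7.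

No allylmetal intermediate is involved, so the geometry cannot scramble.

**Step 15.** An unactivated homoallylic halide may alkylate the stabilised ylide slowly, and proton exchange between ylide and salt could leave a mixture of ylides that would contaminate step 16. Fallback, from 27 back to 29: bromide 27 would be heated with PPh3 to (4-methylpent-3-en-1-yl)triphenylphosphonium bromide F11. Deprotonation with NaN(SiMe3)2 would give the non-stabilised ylide F12, and two equivalents of F12 would be C-acylated with allyl chloroformate (the second equivalent acts as base) to give 29 directly. The α-branch is then in place before the ester is attached, and no alkylation of a stabilised ylide is needed.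

## Further compounds

F1 | step 5 | 3-(tert-butyldimethylsilyloxy)propyl 2,4,6-triisopropylbenzoate | CC(C)c1cc(C(C)C)c(C(=O)OCCCO[Si](C)(C)C(C)(C)C)c(C(C)C)c1
F2 | step 5 | (R)-3-(tert-butyldimethylsilyloxy)-1-(trimethylstannyl)propyl 2,4,6-triisopropylbenzoate | C[Sn](C)(C)[C@H](CCO[Si](C)(C)C(C)(C)C)OC(=O)c1c(C(C)C)cc(C(C)C)cc1C(C)C
F3 | step 5 | (R)-3-(tert-butyldimethylsilyloxy)-1-lithiopropyl 2,4,6-triisopropylbenzoate | [Li][C@H](CCO[Si](C)(C)C(C)(C)C)OC(=O)c1c(C(C)C)cc(C(C)C)cc1C(C)C
F4 | step 5 | lithium boronate complex of F3 and 7 | [Li+].CC1(C)O[B-](C/C=C(\C)CCCO[Si](c2ccccc2)(c2ccccc2)C(C)(C)C)([C@H](CCO[Si](C)(C)C(C)(C)C)OC(=O)c2c(C(C)C)cc(C(C)C)cc2C(C)C)OC1(C)C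
F5 | step 9 | methyl (5S,7E)-11-(tert-butyldiphenylsilyloxy)-2-(dimethoxyphosphoryl)-8-methyl-5-(prop-1-en-2-yl)undec-7-enoate | C=C(C)[C@H](C/C=C(\C)CCCO[Si](c1ccccc1)(c1ccccc1)C(C)(C)C)CCC(C(=O)OC)P(=O)(OC)OC
F6 | step 9 | bis(trimethylsilyl) phosphonate corresponding to F5 | C=C(C)[C@H](C/C=C(\C)CCCO[Si](c1ccccc1)(c1ccccc1)C(C)(C)C)CCC(C(=O)OC)P(=O)(O[Si](C)(C)C)O[Si](C)(C)C
F7 | step 9 | phosphonic dichloride corresponding to F5 | C=C(C)[C@H](C/C=C(\C)CCCO[Si](c1ccccc1)(c1ccccc1)C(C)(C)C)CCC(C(=O)OC)P(=O)(Cl)Cl
F8 | step 4 | tert-butyl[(E)-(5-iodo-4-methylpent-4-en-1-yl)oxy]diphenylsilane | I/C=C(\C)CCCO[Si](c1ccccc1)(c1ccccc1)C(C)(C)C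
F9 | step 4 | [(E)-5-(tert-butyldiphenylsilyloxy)-2-methylpent-1-en-1-yl]lithium | [Li]/C=C(\C)CCCO[Si](c1ccccc1)(c1ccccc1)C(C)(C)C
F10 | step 4 | lithium (chloromethyl)(alkenyl) pinacol boronate complex from F9 | [Li+].CC1(C)O[B-](CCl)(/C=C(\C)CCCO[Si](c2ccccc2)(c2ccccc2)C(C)(C)C)OC1(C)C
F11 | step 15 | (4-methylpent-3-en-1-yl)triphenylphosphonium bromide | CC(C)=CCC[P+](c1ccccc1)(c1ccccc1)c1ccccc1.[Br-]
F12 | step 15 | (4-methylpent-3-en-1-ylidene)triphenyl-λ5-phosphane | CC(C)=CCC=P(c1ccccc1)(c1ccccc1)c1ccccc1
A1 | alternative 1 | tert-butyl ester (at C14) of the target | C=C(C)[C@H](C/C=C(\C)CC/C=C(\CCC=C(C)C)C(=O)OC(C)(C)C)CC/C(=C/CCc1ccoc1)C(=O)OC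
A2 | alternative 1 | methyl (E)-2-iodo-5-(furan-3-yl)pent-2-enoate | COC(=O)/C(I)=C\CCc1ccoc1
A3 | alternative 1 | alkylzinc iodide at C5 of the C5–C18 fragment with tert-butyl ester on C14 | C=C(C)[C@H](C/C=C(\C)CC/C=C(\CCC=C(C)C)C(=O)OC(C)(C)C)CC[Zn]I
A4 | alternative 2 | ethyl (S)-3-[2-(tert-butyldimethylsilyloxy)ethyl]-4-methylpent-4-enoate | C=C(C)[C@H](CC(=O)OCC)CCO[Si](C)(C)C(C)(C)C
A5 | alternative 2 | ethyl (E)-5-(tert-butyldimethylsilyloxy)pent-2-enoate | CCOC(=O)/C=C/CCO[Si](C)(C)C(C)(C)C
A6 | alternative 2 | 4,4,5,5-tetramethyl-2-(prop-1-en-2-yl)-1,3,2-dioxaborolane | C=C(C)B1OC(C)(C)C(C)(C)O1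
A7 | alternative 3 | ethyl (4E,7R)-7-[2-(tert-butyldimethylsilyloxy)ethyl]-4,8-dimethylnona-4,8-dienoate | C=C(C)[C@H](C/C=C(\C)CCC(=O)OCC)CCO[Si](C)(C)C(C)(C)C
A8 | alternative 3 | (5S)-5-[2-(tert-butyldimethylsilyloxy)ethyl]-2,6-dimethylhepta-1,6-dien-3-ol (either C3 epimer) | C=C(C)[C@H](CC(O)C(C)=C)CCO[Si](C)(C)C(C)(C)C
A9 | alternative 3 | triethyl orthoacetate | CCOC(C)(OCC)OCC
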